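In units of the substrate charge, let b be the partner left and q the side product made. The meeting had these flasks, runs and questions before it.

| flask | substrate | partner | second reagent | solid third reagent | remark | time |
|---|---|---|---|---|---|---|
| gamma | 0.50 mM | 1 equiv | 2 equiv | 1.8 equiv | run made earlier |  |
| delta | 0.50 mM | 1.4 equiv | 2 equiv | 1.8 equiv | run made earlier |  |
| alpha | 0.50 mM | 2.2 equiv | 2 equiv | 1.8 equiv | run made earlier |  |
| beta | 0.75 mM | 1 equiv | 2 equiv | 1.8 equiv | run made earlier |  |
| ochre | 0.50 mM | 1.00 equiv (in portions, 2, over 80 s) | 2.00 equiv | 1.80 equiv | first portion at the start, last at 80 s | 3.0 min |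
| amber | 0.50 mM (fed, over 80 s) | 1.00 equiv | 2.00 equiv | 1.80 equiv | all else is in the flask from the start; the feed brings no volume worth counting | 3.0 min |
| teal | 0.50 mM | 1.00 equiv | 2.00 equiv | 1.80 equiv | everything together at the start | 3.0 min |
| red | 0.50 mM | 1.00 equiv (fed, over 80 s) | 2.00 equiv | 1.80 equiv | all else is in the flask from the start; the feed brings no volume worth counting | 3.0 min |

| run | time / min | side product / % | target / % | substrate / % |
|---|---|---|---|---|
| gamma | 0.667 | 14.6 | 24.8 | 12.4 |
| gamma | 1.33 | 15.4 | 49.6 | 2.7 |
| gamma | 2.00 | 18.5 | 62.3 | 2.6 |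
| gamma | 2.50 | 16.8 | 66.6 | 0.1 |
| gamma | 3.00 | 15.1 | 69.0 | 0 |
| delta | 0.333 | 9.2 | 9.8 | 12.7 |
| delta | 0.833 | 7.9 | 40.6 | 1.7 |
| delta | 1.50 | 8.8 | 60.1 | 2.3 |
| delta | 2.50 | 10.2 | 72.9 | 1.1 |
| delta | 4.00 | 11.7 | 75.3 | 0 |
| alpha | 0.250 | 5.6 | 8.8 | 7.4 |
| alpha | 0.500 | 4.9 | 24.6 | 0 |
| alpha | 1.00 | 6.3 | 52.2 | 0.6 |
| alpha | 2.00 | 5.7 | 72.6 | 0 |
| alpha | 4.00 | 4.5 | 81.0 | 0 |
| beta | 0.250 | 11.6 | 4.7 | 22.7 |
| beta | 0.500 | 11.9 | 24.7 | 9.0 |
| beta | 1.00 | 15.9 | 51.3 | 0 |
| beta | 2.00 | 16.4 | 70.0 | 0.5 |
| beta | 4.00 | 15.6 | 73.4 | 0 |

(readings scatter by 1 percentage point)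

- at the start none of the solid third reagent is in solution

- the flask that comes out highest in amount of side product, in percent of the substrate charged; "all alike" if 1.5 percentage points covers them all (ochre / amber / teal / red / all alike)
- amount of side product at the end, in percent of the substrate charged, ochre
- amount of side product at the end, in percent of the substrate charged, amber
- amount of side product at the end, in percent of the substrate charged, teal
- amount of side product at the end, in percent of the substrate charged, red

The chair noted that the last side-product reading barely moves with concentration, 15.1 % in gamma against 15.6 % in beta, but falls with partner, to 4.5 % in alpha. One member doubted two substrates per side product: counted so, beta's last readings sum to 105 %, more than the charge, though that is a reading with its scatter.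

She proposed that each substrate is either captured, at a rate proportional to b, or lost to side product at a rate independent of b. Side rate over capture rate is then ρ/b, the substrate level cancels, and q = ρ ln(charged b / final b), where final b is the charge less one plus q. Gamma gives 0.0799, delta 0.117 and alpha 0.0790. Their mean 0.0921 is ρ, the side-to-capture ratio at unit b, a selectivity factor.

Teal and amber carry b from the same charge to the same end, so she wrote q = ρ ln(1/q) for both, which gives 16.6 % each. She expected red and ochre higher, without a figure.

The forecast differed on amber. It gave 23 % for ochre, 7 % for amber, 15.5 % for teal and 27 % for red, with red highest, and said “Amber: substrate is kept low, about 7%.”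

The flasks gave 33.6 % for ochre, 15.4 % for amber, 16.3 % for teal and 37.9 % for red, with red highest.

    second reagent + intermediate A → intermediate B (k = 33.7 L mol⁻¹ s⁻¹)
    third reagent + intermediate B ⇌ target (K = 21000 L mol⁻¹, k = 204 L mol⁻¹ s⁻¹)
    solid third reagent ⇌ third reagent, rate k3*(cs3 - [third reagent]) while solid is left; crystals form when [third reagent] > cs3 (solubility = 0.330 mM, k = 0.317 s⁻¹)
    substrate + second reagent → side product (k = 11.8 L mol⁻¹ s⁻¹)
    substrate + partner → intermediate A (k = 219 L mol⁻¹ s⁻¹)

Amber and teal end 0.9 percentage points apart, and amber stands at 15.4 % against the forecast's 7 %. The side step runs through second reagent, so ρ goes with its charge. The neighbour of amber with 1.20 equiv of second reagent has ρ = 0.0553, and the same equation gives q = 11.8 %. That flask gave 9.81 %, with 2.55 % of substrate still present at 3.00 min.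

All runs were computed for an exercise; scatter was added.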